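**Plan**

1. Numbering used below (not IUPAC): ring A = C5–C6(=O)–C7=C8–C9(=O)–C10; ring C = C5–C10–C11=C12(CH3)–C13–C14; hydroquinone ring B = C15–C20 (C15 on C14, C20 on C10, OH on C16 and C19); prenyl on C5; "tetracyclic core" = this skeleton.
2. Retrosynthesis: first the oxidation level is removed (two O-methyl groups, C9=O, C7=C8), then the prenyl terminus (cross-metathesis of an allyl group) and the C12–CH3 bond (cross-coupling of an enol triflate). The strategic cut then removes both aryl bonds C14–C15 and C10–C20 at once, and the remaining bicycle falls to a Robinson annulation (C10=C11 and C13–C14) of 2-allylcyclohexane-1,3-dione.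
3. Enabling feature: C14 and C10, the two carbons that carry ring B, are the two β-carbons of a cross-conjugated cyclohexa-2,5-dienone hidden in ring C (carbonyl carbon C12, quaternary 4-position C5). 1,4-Dimethoxybenzene can therefore be stitched across them as a 1,2-bis-nucleophile, and the C12 oxygen leaves the step as the enol triflate that later takes the methyl group.
4. Forward: ring A is bought, ring C is annulated onto it, and the five-membered ring C5–C14–C15–C20–C10 and the seven-membered ring of the benzobicyclo[3.2.1]octene close together in the key step (ring B is bought). Methylation, prenyl formation, ring A oxidation and O-demethylation finish the synthesis.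
5. Stereochemistry: C5 comes from the L-proline-catalysed aldol desymmetrisation; C14 and C10 follow from it, because the arene adds anti to the angular allyl group and the tether allows only a cis 1,3-bridge.

Key step: step 4

Remark: the C5 side chain is carried as allyl and made into prenyl only after the cationic key step, because a trisubstituted alkene would be protonated by TfOH and would attack the dienyl cation. L-proline is taken to induce the sense opposite to D-proline.

**Step 1**
Reactants: 1 cyclohexane-1,3-dione; 2 allyl bromide
Product: 3 2-allylcyclohexane-1,3-dione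
Conditions: KOH, H2O, Cu powder (cat.), rt
Reagents that add atoms: none
Why: C-alkylation of the stabilised 1,3-diketone enolate (SN2) in water, which favours C- over O-allylation; no stereocentre is formed.

**Step 2**
Reactants: 3 2-allylcyclohexane-1,3-dione; 4 methyl vinyl ketone
Product: 6 (8aR)-8a-allyl-3,4,8,8a-tetrahydronaphthalene-1,6(2H,7H)-dione, via triketone 5 (not isolated)
Conditions: Et3N (cat.), neat, rt; then L-proline (cat.), DMSO, rt
Reagents that add atoms: none
Why: Michael addition followed by an L-proline-catalysed intramolecular aldol condensation (Hajos–Parrish–Eder–Sauer–Wiechert variant of the Robinson annulation), in which the enamine of the side-chain ketone should select one of the two enantiotopic ring carbonyls and so set the quaternary C8a (the future C5).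

**Step 3**
Reactants: 6 (8aR)-8a-allyl-3,4,8,8a-tetrahydronaphthalene-1,6(2H,7H)-dione
Product: 7 (8aS)-8a-allyl-3,4-dihydronaphthalene-1,6(2H,8aH)-dione
Conditions: 2,3-dichloro-5,6-dicyano-1,4-benzoquinone (DDQ), 1,4-dioxane, 100 °C
Reagents that add atoms: none
Why: Quinone dehydrogenation of an enone through its cross-conjugated dienol should introduce C7=C8 and give the cross-conjugated dienone, while the saturated ketone enolises too slowly to compete; the stereocentre is untouched (its descriptor changes only because the priorities change).

**Step 4**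
Reactants: 7 (8aS)-8a-allyl-3,4-dihydronaphthalene-1,6(2H,8aH)-dione; 8 1,4-dimethoxybenzene
Product: 12 (5S,10S,14R)-5-allyl enol triflate of the tetracyclic core (C6 ketone; C7–C9 saturated; C11=C12–OSO2CF3; C13 H2; OMe on C16 and C19), via trienyl triflate 9 (not isolated), via triflyloxy-cyclohexadienyl cation 10 (not isolated), via dienyl triflate 11 (not isolated)
Conditions: Tf2O, 2,6-di-tert-butyl-4-methylpyridine, CH2Cl2, −78 to 0 °C; then 1,4-dimethoxybenzene, TfOH, −78 to −30 °C; aq NaHCO3
Reagents that add atoms: trifluoromethanesulfonic anhydride, O=S(=O)(OS(=O)(=O)C(F)(F)F)C(F)(F)F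
Why: Proposed new method: Tf2O and the hindered pyridine should O-triflate the cross-conjugated dienone carbonyl of 7 (more basic than the C6 ketone) and, by loss of a C9 proton, store the whole substrate as trienyl triflate 9; TfOH then reprotonates C9 to cation 10, whose positive charge sits on C14 and C10, the two β-carbons that flank quaternary C5. Arene 8 should attack the unhindered terminus C14 (Friedel–Crafts conjugate arylation) to give dienyl triflate 11, TfOH then protonates the diene terminus C13 so that tertiary allylic C10 becomes the electrophilic centre (C12, the other allyl terminus, is deactivated by OTf), and the free ortho carbon C20 of the tethered arene attacks C10. This closes the five-membered ring C5–C14–C15–C20–C10 in a 5-exo cation–arene cyclisation and, by the same bond, the seven-membered ring C10–C11–C12–C13–C14–C15–C20 of the benzobicyclo[3.2.1]octene, and it leaves the double bond as the acid-stable enol triflate C11=C12. The closest known reaction types are acid-promoted Friedel–Crafts conjugate additions of electron-rich arenes to enones, double Michael annulations of 4,4-disubstituted cyclohexa-2,5-dienones with bis-nucleophiles, and the Tf2O/hindered-base enol triflation of ketones. C14 is set by attack on the face opposite the angular allyl group at C5, the only stereocentre present, and C10 follows from the two-atom tether, which can reach only that same face. The step needs capture by 8 to outrun 1,2- or [3,3]-migration of a C5 substituent (dienone–phenol rearrangement) and needs the second closure to occur at C10; the excess arene at −78 °C, the full conversion of the carbonyl into 9 before strong acid is admitted, the OTf group on C12 and the use of allyl in place of an acid-labile prenyl group are meant to secure both.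

**Step 5**
Reactants: 12 (5S,10S,14R)-5-allyl enol triflate of the tetracyclic core
Product: 13 (5S,10S,14R)-5-allyl-12-methyl tetracyclic ketone (C6 ketone; C7–C9 saturated; C11=C12–CH3; OMe on C16 and C19)
Conditions: Me4Sn, Pd(PPh3)4 (cat.), LiCl, DMF, 80 °C
Reagents that add atoms: tetramethylstannane, C[Sn](C)(C)C
Why: Stille cross-coupling of an alkenyl triflate should replace OTf on C12 by methyl with the double bond fixed at C11=C12; no stereocentre is affected.

**Step 6**
Reactants: 13 (5S,10S,14R)-5-allyl-12-methyl tetracyclic ketone
Product: 14 (5S,10S,14R)-5-prenyl-12-methyl tetracyclic ketone (otherwise as 13)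
Conditions: second-generation Grubbs catalyst (cat.), 2-methylbut-2-ene/CH2Cl2, 40 °C
Reagents that add atoms: 2-methylbut-2-ene, CC=C(C)C
Why: Olefin cross-metathesis of the terminal allyl group with 2-methylbut-2-ene should give the prenyl group with loss of propene, while the trisubstituted ring alkene C11=C12 is too hindered to react; no stereocentre is formed.

**Step 7**
Reactants: 14 (5S,10S,14R)-5-prenyl-12-methyl tetracyclic ketone
Product: 16 (5S,10S,14R)-5-prenyl tetracyclic enone (C6 ketone; C7=C8; C9 H2; C11=C12–CH3; OMe on C16 and C19), via trimethylsilyl enol ether 15 (not isolated)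
Conditions: LiN(SiMe3)2, Me3SiCl, THF, −78 °C; then Pd(OAc)2, MeCN, rt
Reagents that add atoms: none
Why: Saegusa–Ito oxidation, in which the C6 ketone can enolise only towards C7 (C5 is quaternary) and the silyl enol ether should undergo palladation and β-hydride elimination to the C7=C8 enone; no stereocentre is affected.

**Step 8**
Reactants: 16 (5S,10S,14R)-5-prenyl tetracyclic enone
Product: 18 (5S,10R,14R)-16,19-di-O-methyl ether of the target (C6 and C9 ketones; C7=C8), via C9 hydroperoxide 17 (not isolated)
Conditions: KOtBu (cat.), O2 (1 atm), tBuOH/THF, 0 °C to rt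
Reagents that add atoms: dioxygen, O=O
Why: Base-mediated γ-autoxidation of an enone, in which deprotonation is possible only at C9 (no α′-hydrogen), the dienolate should take up O2 at C9, and the secondary hydroperoxide collapses by Kornblum–DeLaMare elimination to the C9 ketone; no stereocentre is affected.

**Step 9**
Reactants: 18 (5S,10R,14R)-16,19-di-O-methyl ether of the target
Product: 20 CNP0513322.1 (5S,10R,14R), via para-quinone 19 (not isolated)
Conditions: (NH4)2Ce(NO3)6, MeCN/H2O, 0 °C; then Na2S2O4, EtOAc/H2O, rt
Reagents that add atoms: water, O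
Why: Oxidative demethylation of the hydroquinone dimethyl ether should give the para-quinone (its oxygens coming from water), which dithionite reduces to the hydroquinone much faster than it touches the non-aromatisable enedione; no stereocentre is affected.

**Compound list**

1 | cyclohexane-1,3-dione | O=C1CCCC(=O)C1 | starting material
2 | allyl bromide (3-bromoprop-1-ene) | C=CCBr | starting material
3 | 2-allylcyclohexane-1,3-dione | C=CCC1C(=O)CCCC1=O | intermediate
4 | methyl vinyl ketone (but-3-en-2-one) | C=CC(C)=O | starting material
5 | 2-allyl-2-(3-oxobutyl)cyclohexane-1,3-dione | C=CCC1(CCC(C)=O)C(=O)CCCC1=O | intermediate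
6 | (8aR)-8a-allyl-3,4,8,8a-tetrahydronaphthalene-1,6(2H,7H)-dione | C=CC[C@@]12C(=O)CCCC1=CC(=O)CC2 | intermediate
7 | (8aS)-8a-allyl-3,4-dihydronaphthalene-1,6(2H,8aH)-dione | C=CC[C@@]12C(=O)CCCC1=CC(=O)C=C2 | intermediate
8 | 1,4-dimethoxybenzene | COc1ccc(OC)cc1 | starting material
9 | (4aS)-4a-allyl-5-oxo-4a,5,6,7-tetrahydronaphthalen-2-yl trifluoromethanesulfonate (trienyl triflate) | C=CC[C@@]12C(=O)CCC=C1C=C(OS(=O)(=O)C(F)(F)F)C=C2 | intermediate
10 | O-triflyl cyclohexadienyl cation derived from 7, as its triflate salt | C=CC[C@@]12C(=O)CCCC1=CC(=[O+]S(=O)(=O)C(F)(F)F)C=C2.[O-]S(=O)(=O)C(F)(F)F | intermediate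
11 | (4R,4aS)-4a-allyl-4-(2,5-dimethoxyphenyl)-5-oxo-4,4a,5,6,7,8-hexahydronaphthalen-2-yl trifluoromethanesulfonate (dienyl triflate; aryl anti to allyl) | C=CC[C@@]12C(=O)CCCC1=CC(OS(=O)(=O)C(F)(F)F)=C[C@@H]2c1cc(OC)ccc1OC | intermediate
12 | (5S,10S,14R)-5-allyl enol triflate of the tetracyclic core: C6 ketone, C7–C9 CH2, C11=C12–OTf, C13 H2, OMe on C16 and C19, arene bridge anti to allyl | C=CC[C@@]12C(=O)CCC[C@@]13C=C(OS(=O)(=O)C(F)(F)F)C[C@@H]2c1c(OC)ccc(OC)c13 | intermediate
13 | (5S,10S,14R)-5-allyl-12-methyl tetracyclic ketone: as 12 with CH3 on C12 | C=CC[C@@]12C(=O)CCC[C@@]13C=C(C)C[C@@H]2c1c(OC)ccc(OC)c13 | intermediate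
14 | (5S,10S,14R)-5-prenyl-12-methyl tetracyclic ketone: as 13 with prenyl on C5 | CC(C)=CC[C@@]12C(=O)CCC[C@@]13C=C(C)C[C@@H]2c1c(OC)ccc(OC)c13 | intermediate
15 | C6 trimethylsilyl enol ether of 14 (C6=C7; configuration unchanged) | CC(C)=CC[C@@]12C(O[Si](C)(C)C)=CCC[C@@]13C=C(C)C[C@@H]2c1c(OC)ccc(OC)c13 | intermediate
16 | (5S,10S,14R)-5-prenyl tetracyclic enone: C6 ketone, C7=C8, C9 H2, otherwise as 14 | CC(C)=CC[C@@]12C(=O)C=CC[C@@]13C=C(C)C[C@@H]2c1c(OC)ccc(OC)c13 | intermediate
17 | C9 hydroperoxide of 16 (C9 configuration not relevant) | CC(C)=CC[C@@]12C(=O)C=CC(OO)[C@@]13C=C(C)C[C@@H]2c1c(OC)ccc(OC)c13 | intermediate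
18 | (5S,10R,14R)-16,19-di-O-methyl ether of the target: C6 and C9 ketones, C7=C8 | CC(C)=CC[C@@]12C(=O)C=CC(=O)[C@@]13C=C(C)C[C@@H]2c1c(OC)ccc(OC)c13 | intermediate
19 | (5S,10S,14R)-para-quinone of the target: ring B as C16,C19-quinone | CC(C)=CC[C@@]12C(=O)C=CC(=O)[C@@]13C=C(C)C[C@@H]2C1=C3C(=O)C=CC1=O | intermediate
20 | CNP0513322.1, (5S,10R,14R): prenyl on C5 syn to the C11–C13 bridge, hydroquinone bridge across C14 and C10 | CC(C)=CC[C@@]12C(=O)C=CC(=O)[C@@]13C=C(C)C[C@@H]2c1c(O)ccc(O)c13 | target

**Step count**

Total steps: 9. Longest linear sequence: 9 steps, from cyclohexane-1,3-dione; 1,4-dimethoxybenzene enters in step 4.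

**Steps most likely to fail**

Step 4 (the proposed new method). What may go wrong: migration of the allyl or acyl substituent of C5 in the cation with aromatisation of ring C, triflation of the C6 ketone in competition with the dienone carbonyl, and a second ring closure at C12 instead of C10. The fallback uses known reaction types, sets out from 7 and returns at 12. Copper-catalysed conjugate addition of 2,5-dimethoxyphenylmagnesium bromide (CuBr·SMe2 cat., THF, −78 °C, then aqueous NH4Cl) should deliver the aryl group to the less substituted β-carbon C14, anti to the allyl group, and give aryl enone F1. tert-Butyldimethylsilyl triflate with 2,6-di-tert-butyl-4-methylpyridine (CH2Cl2, −78 to 0 °C) should then close the C10–C20 bond by a silyl-triflate-mediated intramolecular Friedel–Crafts conjugate addition that stops at the regiodefined silyl enol ether F2. MeLi (THF, 0 °C) frees lithium enolate F3, which PhNTf2 triflates on oxygen to give 12.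

Step 8. What may go wrong: oxygenation at the α-carbon C7 instead of C9, and nucleophilic epoxidation of the newly formed enedione by the hydroperoxide anion. The fallback sets out from 16 and returns at 18. tert-Butyldimethylsilyl triflate and Et3N convert 16 into 2-silyloxy diene F4 (γ-deprotonation is the only one possible). Dimethyldioxirane (acetone, −78 °C) attacks its terminal carbon C9 in a vinylogous Rubottom oxidation and gives γ-hydroxy enone F5 after desilylation, and Dess–Martin periodinane oxidises F5 to 18.

Step 3. What may go wrong: thermal [3,3]-shift of the angular allyl group with aromatisation of ring C at 100 °C, and dehydrogenation into ring A. The fallback sets out from 6 and returns at 7. Ethane-1,2-diol with TsOH protects the saturated C1 ketone selectively as ketal F6. LiN(iPr)2 and Me3SiCl at −78 °C give the cross-conjugated silyl dienol ether F7, Pd(OAc)2 in MeCN at rt dehydrogenates it (Saegusa–Ito) to dienone ketal F8, and dilute aqueous HCl in THF returns 7.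

**Further compounds**

F1 | step 4 | (4R,4aS)-4a-allyl-4-(2,5-dimethoxyphenyl)-4,4a,7,8-tetrahydronaphthalene-2,5(3H,6H)-dione (aryl enone, aryl anti to allyl) | C=CC[C@@]12C(=O)CCCC1=CC(=O)C[C@@H]2c1cc(OC)ccc1OC
F2 | step 4 | C12 tert-butyldimethylsilyl enol ether analogue of 12 (C11=C12–OSi) | C=CC[C@@]12C(=O)CCC[C@@]13C=C(O[Si](C)(C)C(C)(C)C)C[C@@H]2c1c(OC)ccc(OC)c13
F3 | step 4 | lithium C11=C12 enolate corresponding to F2 | C=CC[C@@]12C(=O)CCC[C@@]13C=C([O-])C[C@@H]2c1c(OC)ccc(OC)c13.[Li+]
F4 | step 8 | C6 tert-butyldimethylsilyloxy C6=C7–C8=C9 diene derived from 16 | CC(C)=CC[C@@]12C(O[Si](C)(C)C(C)(C)C)=CC=C[C@@]13C=C(C)C[C@@H]2c1c(OC)ccc(OC)c13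
F5 | step 8 | C9 hydroxy enone derived from 16 (C9 configuration not relevant) | CC(C)=CC[C@@]12C(=O)C=CC(O)[C@@]13C=C(C)C[C@@H]2c1c(OC)ccc(OC)c13
F6 | step 3 | C1 ethylene ketal of 6 | C=CC[C@@]12C3(OCCO3)CCCC1=CC(=O)CC2
F7 | step 3 | cross-conjugated trimethylsilyl dienol ether of F6 (C6–OSi, C6=C7) | C=CC[C@@]12C3(OCCO3)CCCC1=CC(O[Si](C)(C)C)=CC2
F8 | step 3 | C1 ethylene ketal of 7 | C=CC[C@@]12C3(OCCO3)CCCC1=CC(=O)C=C2
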